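**Retrosynthetic overview**
- Luzonoid A ⇒ Heck arylation of a C7 acrylate with 4-iodophenol; the C11 CH2OH comes from Stille hydroxymethylation of a C3=C4 enol triflate (from the C4 ketone).
- 7β-Acyloxy/8α-OH/10-OH ⇒ titanium-mediated opening of a 7α,8α-epoxy-10-ol by acrylic acid at C7 (inversion) ⇐ asymmetric epoxidation of the C7=C8 allylic alcohol ⇐ borohydride reduction of a C10 thioester.
- Cyclopentene ring (C6, C7, C8, C10) ⇒ phosphine-catalysed [3+2] annulation of an allenic thioester onto the pyranone enone, anti to the C1 isovalerate (sets C5 and C9).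
- Key step: Achmatowicz oxidative ring expansion of furfuryl alcohol (furan → 6-hydroxypyranone), which delivers the whole pyran ring with its enone, ketone and lactol handles; C1 is then fixed by dynamic kinetic acylation with isovaleric acid.
- Ring order: pyran ring first (ring expansion), cyclopentane second (annulation); no protecting groups.

Convention in the names: iridoid numbering (ring atoms C1 acetal carbon, O2, C3, C4, C5, C6, C7, C8, C9; C10 on C8; C11 on C4); β is the face of H-5 and H-9, α the opposite face.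

Step 1
Reactants: 1 furfuryl alcohol (furan-2-ylmethanol)
Product: 2 6-hydroxy-2H-pyran-3(6H)-one (racemic lactol)
Conditions: mCPBA (1.05 equiv), CH2Cl2, 0 °C to rt
Reagents that add atoms: mCPBA (3-chloroperoxybenzoic acid), OOC(=O)c1cccc(Cl)c1
Why: Achmatowicz rearrangement, in which oxidation of the furan gives a ring-opened cis-enedione that recloses as the six-membered lactol, so this oxidative ring expansion builds the complete pyran ring (C1, O2, C3, C4, C5, C9) with the lactol centre still racemic and labile.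

Step 2
Reactants: 2 6-hydroxy-2H-pyran-3(6H)-one; 3 isovaleric acid (3-methylbutanoic acid)
Product: 5 (2S)-5-oxo-5,6-dihydro-2H-pyran-2-yl 3-methylbutanoate, via 3-methylbutanoic pivalic anhydride 4 (not isolated)
Conditions: Piv2O (1.2 equiv), (S)-benzotetramisole (5 mol%), iPr2NEt (1.5 equiv), toluene, 0 °C
Reagents that add atoms: pivalic anhydride, CC(C)(C)C(=O)OC(=O)C(C)(C)C (its pivaloyl group is found only in 4)
Why: Isothiourea-catalysed dynamic kinetic asymmetric acylation with mixed-anhydride activation, in which the lactol epimerises by ring–chain tautomerism while the chiral acyl-isothiouronium acylates one lactol enantiomer only, setting C1 as S (sense of induction assigned by analogy with related lactols and to be confirmed by chiral HPLC).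

Step 3
Reactants: 6 but-3-ynoic acid; 7 ethanethiol
Product: 9 S-ethyl buta-2,3-dienethioate, via S-ethyl but-3-ynethioate 8 (not isolated)
Conditions: DCC (1.05 equiv), DMAP (2 mol%), CH2Cl2, −20 °C, thiol as limiting reagent; filter; then Et3N (5 mol%), 0 °C
Reagents that add atoms: none
Why: Steglich-type thioesterification followed by base-catalysed propargyl-to-allenyl isomerisation driven by conjugation, with the thiol consumed before the allene forms so that thia-Michael addition is avoided (no stereocentre).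

Step 4
Reactants: 5 (2S)-5-oxo-5,6-dihydro-2H-pyran-2-yl 3-methylbutanoate; 9 S-ethyl buta-2,3-dienethioate
Product: 10 S-ethyl (1S,4aS,7aS)-1-[(3-methylbutanoyl)oxy]-4-oxo-1,3,4,4a,5,7a-hexahydrocyclopenta[c]pyran-7-carbothioate
Conditions: PPh3 (10 mol%), toluene, rt to 50 °C, slow addition of 9
Reagents that add atoms: none
Why: Proposed new method: a Lu-type phosphine-catalysed [3+2] annulation in which an allenic thioester replaces the usual allenoate, where PPh3 adds to the central allene carbon to give a zwitterion whose thioester-stabilised α-carbon adds to the enone β-carbon (C9) anti to the pseudo-axial C1 acyloxy group, the enolate (C5) closes onto the vinylphosphonium, and proton shift then β-elimination releases PPh3, so this stepwise polar sequence gives the cis-fused cyclopentene with H-5 and H-9 cis to the C1 ester, the closest known reaction being the PPh3-catalysed annulation of buta-2,3-dienoate esters with 6-acyloxy-2H-pyran-3(6H)-ones.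

Step 5
Reactants: 10 S-ethyl (1S,4aS,7aS)-1-[(3-methylbutanoyl)oxy]-4-oxo-1,3,4,4a,5,7a-hexahydrocyclopenta[c]pyran-7-carbothioate
Product: 11 S-ethyl (1S,4aS,7aS)-1-[(3-methylbutanoyl)oxy]-4-{[(trifluoromethyl)sulfonyl]oxy}-1,4a,5,7a-tetrahydrocyclopenta[c]pyran-7-carbothioate
Conditions: KN(SiMe3)2 (1.05 equiv), THF, −78 °C; then PhNTf2 (1.1 equiv), −78 °C
Reagents that add atoms: N-phenylbis(trifluoromethanesulfonimide) (PhNTf2), O=S(=O)(N(c1ccccc1)S(=O)(=O)C(F)(F)F)C(F)(F)F
Why: Kinetic enolisation at the less hindered, oxygen-activated C3 methylene and O-sulfonylation give the C3=C4 enol triflate regioselectively, and at −78 °C the ring-fusion centre C5 is not touched.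

Step 6
Reactants: 11 S-ethyl (1S,4aS,7aS)-1-[(3-methylbutanoyl)oxy]-4-{[(trifluoromethyl)sulfonyl]oxy}-1,4a,5,7a-tetrahydrocyclopenta[c]pyran-7-carbothioate
Product: 12 (1S,4aS,7aS)-7-(hydroxymethyl)-4-{[(trifluoromethyl)sulfonyl]oxy}-1,4a,5,7a-tetrahydrocyclopenta[c]pyran-1-yl 3-methylbutanoate
Conditions: NaBH4 (1.5 equiv), CeCl3·7H2O (1 equiv), THF/EtOH (1:1), −20 °C
Reagents that add atoms: none
Why: Chemoselective borohydride reduction of a thioester under Luche-type 1,2-conditions, which works because a thioester is far more electrophilic towards NaBH4 than an oxygen ester, so the isovalerate and the enol triflate survive (no new stereocentre).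

Step 7
Reactants: 12 (1S,4aS,7aS)-7-(hydroxymethyl)-4-{[(trifluoromethyl)sulfonyl]oxy}-1,4a,5,7a-tetrahydrocyclopenta[c]pyran-1-yl 3-methylbutanoate
Product: 13 (1S,4aS,6R,7R,7aS)-6,7-epoxy-7-(hydroxymethyl)-4-{[(trifluoromethyl)sulfonyl]oxy}-1,4a,5,6,7,7a-hexahydrocyclopenta[c]pyran-1-yl 3-methylbutanoate (the 7α,8α-epoxide in iridoid numbering)
Conditions: Ti(OiPr)4 (1.0 equiv), D-(−)-diethyl tartrate (1.2 equiv), t-BuOOH (2 equiv, in decane), 4 Å MS, CH2Cl2, −20 °C
Reagents that add atoms: tert-butyl hydroperoxide, CC(C)(C)OO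
Why: Sharpless asymmetric epoxidation under reagent control, in which D-(−)-diethyl tartrate (the antipode that turns (E)-alk-2-en-1-ols into (2R,3R)-epoxides) delivers oxygen to the face of C7=C8 anti to H-9, setting C7 and C8 as the 7α,8α-epoxide against the convex-face bias of the cis-fused bicycle.

Step 8
Reactants: 13 (1S,4aS,6R,7R,7aS)-6,7-epoxy-7-(hydroxymethyl)-4-{[(trifluoromethyl)sulfonyl]oxy}-1,4a,5,6,7,7a-hexahydrocyclopenta[c]pyran-1-yl 3-methylbutanoate; 14 acrylic acid
Product: 15 (1S,4aS,6S,7R,7aS)-7-hydroxy-7-(hydroxymethyl)-6-(prop-2-enoyloxy)-4-{[(trifluoromethyl)sulfonyl]oxy}-1,4a,5,6,7,7a-hexahydrocyclopenta[c]pyran-1-yl 3-methylbutanoate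
Conditions: Ti(OiPr)4 (1.5 equiv), acrylic acid (2 equiv), BHT (cat.), CH2Cl2, rt
Reagents that add atoms: none
Why: Titanium-mediated (Caron–Sharpless type) opening of a 2,3-epoxy alcohol by a carboxylic acid, in which chelation of the C10 alkoxide and the epoxide oxygen to titanium directs the carboxylate to the distal secondary carbon C7 with SN2 inversion from the open β face, giving the 7β-ester and leaving the 8α tertiary OH and the C10 OH free.

Step 9
Reactants: 15 (1S,4aS,6S,7R,7aS)-7-hydroxy-7-(hydroxymethyl)-6-(prop-2-enoyloxy)-4-{[(trifluoromethyl)sulfonyl]oxy}-1,4a,5,6,7,7a-hexahydrocyclopenta[c]pyran-1-yl 3-methylbutanoate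
Product: 16 (1S,4aS,6S,7R,7aS)-7-hydroxy-4,7-bis(hydroxymethyl)-6-(prop-2-enoyloxy)-1,4a,5,6,7,7a-hexahydrocyclopenta[c]pyran-1-yl 3-methylbutanoate
Conditions: Bu3SnCH2OH (1.5 equiv), Pd(PPh3)4 (5 mol%), LiCl (3 equiv), BHT (cat.), 1,4-dioxane, 80 °C
Reagents that add atoms: (tributylstannyl)methanol, CCCC[Sn](CCCC)(CCCC)CO
Why: Stille cross-coupling (Kosugi hydroxymethylation) of the enol triflate installs C11 directly at the alcohol oxidation level under neutral conditions, so no hydride is needed and all esters, the acyl acetal and the free diol are tolerated (no stereocentre).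

Step 10
Reactants: 16 (1S,4aS,6S,7R,7aS)-7-hydroxy-4,7-bis(hydroxymethyl)-6-(prop-2-enoyloxy)-1,4a,5,6,7,7a-hexahydrocyclopenta[c]pyran-1-yl 3-methylbutanoate; 17 4-iodophenol
Product: 18 luzonoid A
Conditions: Pd(OAc)2 (5 mol%), NaHCO3 (2.5 equiv), Bu4NCl (1 equiv), DMF, 50 °C
Reagents that add atoms: none
Why: Mizoroki–Heck arylation of the acrylate under ligand-free Jeffery conditions, where syn-insertion and syn-β-hydride elimination give the (E)-4-hydroxycinnamate while the trisubstituted enol ether, the acyl acetal and the free hydroxyls are inert.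

**Compound list**
1 | furfuryl alcohol (furan-2-ylmethanol) | OCc1ccco1 | starting material
2 | 6-hydroxy-2H-pyran-3(6H)-one (racemic) | OC1OCC(=O)C=C1 | intermediate
3 | isovaleric acid (3-methylbutanoic acid) | CC(C)CC(=O)O | starting material
4 | 3-methylbutanoic pivalic anhydride (not isolated) | CC(C)CC(=O)OC(=O)C(C)(C)C | intermediate
5 | (2S)-5-oxo-5,6-dihydro-2H-pyran-2-yl 3-methylbutanoate | CC(C)CC(=O)O[C@@H]1OCC(=O)C=C1 | intermediate
6 | but-3-ynoic acid | C#CCC(=O)O | starting material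
7 | ethanethiol | CCS | starting material
8 | S-ethyl but-3-ynethioate (not isolated) | C#CCC(=O)SCC | intermediate
9 | S-ethyl buta-2,3-dienethioate | C=C=CC(=O)SCC | intermediate
10 | S-ethyl (1S,4aS,7aS)-1-[(3-methylbutanoyl)oxy]-4-oxo-1,3,4,4a,5,7a-hexahydrocyclopenta[c]pyran-7-carbothioate | CC(C)CC(=O)O[C@@H]1OCC(=O)[C@H]2CC=C(C(=O)SCC)[C@@H]12 | intermediate
11 | S-ethyl (1S,4aS,7aS)-1-[(3-methylbutanoyl)oxy]-4-{[(trifluoromethyl)sulfonyl]oxy}-1,4a,5,7a-tetrahydrocyclopenta[c]pyran-7-carbothioate | CC(C)CC(=O)O[C@@H]1OC=C(OS(=O)(=O)C(F)(F)F)[C@H]2CC=C(C(=O)SCC)[C@@H]12 | intermediate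
12 | (1S,4aS,7aS)-7-(hydroxymethyl)-4-{[(trifluoromethyl)sulfonyl]oxy}-1,4a,5,7a-tetrahydrocyclopenta[c]pyran-1-yl 3-methylbutanoate | CC(C)CC(=O)O[C@@H]1OC=C(OS(=O)(=O)C(F)(F)F)[C@H]2CC=C(CO)[C@@H]12 | intermediate
13 | (1S,4aS,6R,7R,7aS)-6,7-epoxy-7-(hydroxymethyl)-4-{[(trifluoromethyl)sulfonyl]oxy}-1,4a,5,6,7,7a-hexahydrocyclopenta[c]pyran-1-yl 3-methylbutanoate (7α,8α-epoxide) | CC(C)CC(=O)O[C@@H]1OC=C(OS(=O)(=O)C(F)(F)F)[C@H]2C[C@H]3O[C@@]3(CO)[C@@H]12 | intermediate
14 | acrylic acid | C=CC(=O)O | starting material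
15 | (1S,4aS,6S,7R,7aS)-7-hydroxy-7-(hydroxymethyl)-6-(prop-2-enoyloxy)-4-{[(trifluoromethyl)sulfonyl]oxy}-1,4a,5,6,7,7a-hexahydrocyclopenta[c]pyran-1-yl 3-methylbutanoate | CC(C)CC(=O)O[C@@H]1OC=C(OS(=O)(=O)C(F)(F)F)[C@H]2C[C@H](OC(=O)C=C)[C@](O)(CO)[C@@H]12 | intermediate
16 | (1S,4aS,6S,7R,7aS)-7-hydroxy-4,7-bis(hydroxymethyl)-6-(prop-2-enoyloxy)-1,4a,5,6,7,7a-hexahydrocyclopenta[c]pyran-1-yl 3-methylbutanoate | CC(C)CC(=O)O[C@@H]1OC=C(CO)[C@H]2C[C@H](OC(=O)C=C)[C@](O)(CO)[C@@H]12 | intermediate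
17 | 4-iodophenol | Oc1ccc(I)cc1 | starting material
18 | luzonoid A, (1S,4aS,6S,7R,7aS)-7-hydroxy-4,7-bis(hydroxymethyl)-6-{[(2E)-3-(4-hydroxyphenyl)prop-2-enoyl]oxy}-1,4a,5,6,7,7a-hexahydrocyclopenta[c]pyran-1-yl 3-methylbutanoate | CC(C)CC(=O)O[C@@H]1OC=C(CO)[C@H]2C[C@H](OC(=O)/C=C/c3ccc(O)cc3)[C@](O)(CO)[C@@H]12 | target

Total step count: 10. Longest linear sequence: 9 steps (1, 2, 4, 5, 6, 7, 8, 9, 10); step 3 is a one-step side branch.

**Three steps most likely to fail**

Step 7 (epoxidation on the concave α face, mismatched with the substrate's convex-face bias). The fallback sets out from 12 and replaces reagent control by substrate-controlled anti addition. NBS in THF/H2O at 0 °C forms the bromonium ion on the convex β face, and water opens it at the tertiary carbon C8 from the α face. This gives (1S,4aS,6S,7R,7aS)-6-bromo-7-hydroxy-7-(hydroxymethyl)-4-{[(trifluoromethyl)sulfonyl]oxy}-1,4a,5,6,7,7a-hexahydrocyclopenta[c]pyran-1-yl 3-methylbutanoate F5 (7β-Br, 8α-OH). Anhydrous K2CO3 in acetone at rt then closes the 8α-alkoxide onto C7 with inversion, and the route is rejoined at 13.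

Step 4 (the proposed new annulation with an allenic thioester). The fallback sets out from 5 and uses the known allenoate annulation. Methyl buta-2,3-dienoate (C=C=CC(=O)OC) with PPh3 (10 mol%) in toluene gives methyl (1S,4aS,7aS)-1-[(3-methylbutanoyl)oxy]-4-oxo-1,3,4,4a,5,7a-hexahydrocyclopenta[c]pyran-7-carboxylate F1. LiI in refluxing ethyl acetate then cleaves the methyl ester by SN2 attack at the methyl group, leaving the isovalerate alone, to give (1S,4aS,7aS)-1-[(3-methylbutanoyl)oxy]-4-oxo-1,3,4,4a,5,7a-hexahydrocyclopenta[c]pyran-7-carboxylic acid F2. DCC/DMAP coupling of F2 with ethanethiol 7 rejoins the route at 10.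

Step 6 (1,2-reduction of a conjugated thioester beside an acyl acetal; conjugate reduction or loss of the isovalerate are the risks). The fallback sets out from 11 and separates activation from reduction. Thiophilic hydrolysis with AgNO3 in THF/H2O with 2,6-lutidine gives (1S,4aS,7aS)-1-[(3-methylbutanoyl)oxy]-4-{[(trifluoromethyl)sulfonyl]oxy}-1,4a,5,7a-tetrahydrocyclopenta[c]pyran-7-carboxylic acid F3. Isobutyl chloroformate and N-methylmorpholine in THF at −15 °C convert F3 into the (2-methylpropyl carbonic) anhydride of F3 F4, which is reduced in the same flask with NaBH4/H2O at −15 °C. This is strictly 1,2, since an acyl carbonate has no conjugate pathway at this temperature, and it rejoins the route at 12.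

Further compounds
F1 | step 4 | methyl (1S,4aS,7aS)-1-[(3-methylbutanoyl)oxy]-4-oxo-1,3,4,4a,5,7a-hexahydrocyclopenta[c]pyran-7-carboxylate | CC(C)CC(=O)O[C@@H]1OCC(=O)[C@H]2CC=C(C(=O)OC)[C@@H]12
F2 | step 4 | (1S,4aS,7aS)-1-[(3-methylbutanoyl)oxy]-4-oxo-1,3,4,4a,5,7a-hexahydrocyclopenta[c]pyran-7-carboxylic acid | CC(C)CC(=O)O[C@@H]1OCC(=O)[C@H]2CC=C(C(=O)O)[C@@H]12
F3 | step 6 | (1S,4aS,7aS)-1-[(3-methylbutanoyl)oxy]-4-{[(trifluoromethyl)sulfonyl]oxy}-1,4a,5,7a-tetrahydrocyclopenta[c]pyran-7-carboxylic acid | CC(C)CC(=O)O[C@@H]1OC=C(OS(=O)(=O)C(F)(F)F)[C@H]2CC=C(C(=O)O)[C@@H]12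
F4 | step 6 | (2-methylpropyl carbonic) anhydride of F3 | CC(C)CC(=O)O[C@@H]1OC=C(OS(=O)(=O)C(F)(F)F)[C@H]2CC=C(C(=O)OC(=O)OCC(C)C)[C@@H]12
F5 | step 7 | (1S,4aS,6S,7R,7aS)-6-bromo-7-hydroxy-7-(hydroxymethyl)-4-{[(trifluoromethyl)sulfonyl]oxy}-1,4a,5,6,7,7a-hexahydrocyclopenta[c]pyran-1-yl 3-methylbutanoate | CC(C)CC(=O)O[C@@H]1OC=C(OS(=O)(=O)C(F)(F)F)[C@H]2C[C@H](Br)[C@](O)(CO)[C@@H]12
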